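At the time of reading, 2.0 h, each flask is judged by one number: the share of target in target plus over-reaction product, the selectivity.

| flask | starting material | second substrate | partner | free catalyst | remark | time |
|---|---|---|---|---|---|---|
| midnight | 20 mM | 10 mM | 22 mM | 10 µM | run made earlier |  |
| summer | 20 mM | 5 mM | 22 mM | 10 µM | run made earlier |  |
| autumn | 20 mM | 7.5 mM | 22 mM | 10 µM | run made earlier |  |
| north-west | 20 mM | 10.0 mM (fed, over 80 min) | 22.0 mM | 10 µM | all else is in the flask from the start; the feed brings no volume worth counting | 2.0 h |
| south-west | 20 mM | 10.0 mM | 22.0 mM | 10 µM | everything together at the start | 2.0 h |
| south-east | 20 mM | 10.0 mM (fed, over 20 min) | 22.0 mM | 10 µM | all else is in the flask from the start; the feed brings no volume worth counting | 2.0 h |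
| north-east | 20 mM (fed, over 80 min) | 10.0 mM | 22.0 mM | 10 µM | all else is in the flask from the start; the feed brings no volume worth counting | 2.0 h |

midnight run (percent of the starting material charged)

| time / min | target / % | over-reaction product / % |
|---|---|---|
| 20.0 | 5.8 | 0.5 |
| 40.0 | 11.2 | 2.4 |
| 50.0 | 13.5 | 1.3 |
| 80.0 | 17.6 | 3.3 |

summer run (percent of the starting material charged)

| time / h | target / % | over-reaction product / % |
|---|---|---|
| 0.333 | 6.4 | 0.6 |
| 0.833 | 13.8 | 1.6 |
| 1.50 | 18.3 | 4.8 |
| 2.50 | 23.3 | 8.2 |

autumn run (percent of the starting material charged)

| time / h | target / % | over-reaction product / % |
|---|---|---|
| 0.200 | 4.0 | 0.2 |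
| 0.417 | 7.8 | 0.1 |
| 1.00 | 14.9 | 2.5 |
| 2.50 | 22.1 | 7.5 |

(scatter of a reading: 0.5 percentage points)

- on the list of suspects stand: partner + catalyst intermediate B -> free catalyst + second product; partner + catalyst intermediate A <-> free catalyst + target; second substrate + free catalyst <-> catalyst intermediate B; partner + free catalyst + target -> free catalyst + over-reaction product; starting material + free catalyst <-> catalyst intermediate A

* the flask that comes out highest in share of target in target plus over-reaction product, or "all alike" when all lie within 1.5 percentage points (north-west / south-west / south-east / north-east / all alike)
* share of target in target plus over-reaction product at the end, north-west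
* share of target in target plus over-reaction product at the end, south-west
* share of target in target plus over-reaction product at the end, south-east
* share of target in target plus over-reaction product at the end, north-east

We treat over-reaction product as a small correction to target, and we take target to go over at a steady average rate. Over-reaction product is then target times the ratio of two times, and the share is one over one plus that ratio.

The first time comes from the summer run: the area under its target curve divided by its last over-reaction reading gives 4.59 h, the life of target against over-reaction. The autumn run, with 7.5 mM of second substrate against 5 mM, reads 4.81 h.

The second time is the mean age of the target standing at the reading, and the recipe shapes it. For a straight rise from the start, the age is 1.00 h, half the run, so our share is 82.1 %. We expect this for south-west, and for south-east and north-west too, whose starting material also stands in the flask from the start. In north-east, target forms in step with starting material fed over 80 min, then steadily. The age is then 0.722 h and the share 86.4 %. We commit to north-east, higher by 4.3 percentage points.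

The forecast also names north-east, with 86 % there, but it gives lower values than ours elsewhere: 76.5 % for north-west, 78 % for south-west, 77.5 % for south-east. Its ground: “Feeding starting material keeps target low for most of the run.”

The flasks give 76.6 % in north-west, 79.6 % in south-west, 78.8 % in south-east and 83.8 % in north-east, so north-east stands highest.

    partner + catalyst intermediate B → free catalyst + second product (k = 33000 M⁻¹ min⁻¹)
    partner + catalyst intermediate A ⇌ free catalyst + target (K = 2.70, k = 860 M⁻¹ min⁻¹)
    second substrate + free catalyst ⇌ catalyst intermediate B (K = 90.0 M⁻¹, k = 2700 M⁻¹ min⁻¹)
    partner + free catalyst + target → free catalyst + over-reaction product (k = 48000 M⁻² min⁻¹)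
    starting material + free catalyst ⇌ catalyst intermediate A (K = 47.0 M⁻¹, k = 3000 M⁻¹ min⁻¹)

Read back through 4.59 h, north-east has a target age of 0.887 h and north-west 1.40 h. The reading time is 0.436 of that life, and north-east has not come to rest: at 20.0 h its target has gone from 14.9 % to 13.2 %, its over-reaction product from 2.88 % to 19.7 %, and its share has fallen to 40.1 %. North-west, at the same late time, stands at a share of 37.4 %.

The earlier runs and the new flask are calculated on assumed constants; the scatter is artificial.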